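(The data come from a simulation for an exercise; noise was put on by code.)

- The maple run climbs from 1.9% at 1.50 min to 6.7% at 3.00 min: twice the time brings 3.53 times the target, a reading close to a square law in time and far from a straight line.

| flask | starting material | second substrate | precatalyst | temperature | remark | time |
|---|---|---|---|---|---|---|
| ash | 20 mM | 0.097 equiv | 0.034 mol% | −30 °C | run made earlier |  |
| maple | 20 mM | 0.60 equiv | 0.034 mol% | −2 °C | run made earlier |  |
| cedar | 9.4 mM | 0.50 equiv | 0.034 mol% | −30 °C | run made earlier |  |
| epsilon | 20 mM | 0.500 equiv | 0.034 mol% | 5 °C |  | 6.0 min |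
| eta | 10 mM | 0.120 equiv | 0.034 mol% | −25 °C |  | 6.0 min |
| gamma | 12 mM | 0.500 equiv | 0.008 mol% | 20 °C |  | 6.0 min |
| theta | 5.0 mM | 0.750 equiv | 0.06 mol% | 5 °C |  | 6.0 min |

| run | time / min | target / % |
|---|---|---|
| ash | 2.50 | 0 |
| ash | 6.00 | 0 |
| ash | 12.0 | 0.8 |
| ash | 15.0 | 0.2 |
| maple | 0.833 | 1.0 |
| maple | 1.50 | 1.9 |
| maple | 2.50 | 4.4 |
| maple | 3.00 | 6.7 |
| cedar | 1.33 | 0.2 |
| cedar | 3.00 | 0 |
| cedar | 8.00 | 0.5 |
| cedar | 15.0 | 0 |

(each reading ± 0.3 percentage points)

* ranking by amount of target, in percent of the starting material charged, from high to low, at 6.0 min (epsilon / eta / gamma / theta)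
* the amount of target, in percent of the starting material charged of the flask you put first, at 6.0 min
* the amount of target, in percent of the starting material charged of the flask you put last, at 6.0 min

- candidate steps: free enzyme -> unfolded enzyme; starting material + free enzyme <-> complex A; complex A -> free enzyme + target; second substrate + free enzyme <-> complex B; complex B -> free enzyme + second product; 2 free enzyme -> spent catalyst; precatalyst -> free enzyme

- The reckoning freezes one thing: precatalyst releases free enzyme at a steady rate, so c(free enzyme) grows in proportion to time. Loss of starting material is then pseudo-first-order with a rising rate constant, and ln(charge/remainder) grows with the square of time. Maple's last reading gives 0.0878 min⁻¹, the induction coefficient g, the square root of ln(charge/remainder) divided by time, with the remainder taken as charge minus target.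
- Time: at 6.0 min, the square of g times time gives an exponent of 0.277, hence 24.2% target at maple's temperature and catalyst charge. Epsilon has that catalyst charge, so this figure serves as its floor.
- Temperature: the ash run, at −30 °C, reads 0.2% at 15.0 min, inside the scatter of 0.3 percentage points. Its coefficient of 0.00298 min⁻¹ is far smaller than g. Epsilon, at 5 °C, should therefore lie above the floor, and eta, at −25 °C, should stay near the cold runs, last.
- Catalyst: the square of g should scale with the catalyst concentration, starting material times loading. Theta has 0.441 of epsilon's at the same temperature, so theta should stand below epsilon. Gamma has 0.141 of it and is warmer, so its third place is the least firm step of this reckoning.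
- Second substrate: ash (0.097 equiv) and cedar (0.50 equiv) both stay at or below 0.8% and differ in starting material as well, so they are no clean test of second substrate. Epsilon's 0.500 equiv lies close to maple's 0.60 equiv, so g is carried over unchanged.
- The forecast gives the same order, epsilon > theta > gamma > eta, with 40% and 0.4%, reckoning that warming “perhaps doubles that”.
- The flasks give epsilon > theta > gamma > eta, with 42.0% in epsilon, 30.0% in theta, 6.43% in gamma and 0.224% in eta.

    free enzyme → unfolded enzyme (k = 6.80 × 10⁻⁵ s⁻¹, Ea = 250 kJ mol⁻¹)
    starting material + free enzyme ⇌ complex A (K = 38.0 M⁻¹, k = 26000 M⁻¹ s⁻¹, Ea = 28.0 kJ mol⁻¹, ΔH = −54.0 kJ mol⁻¹)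
    complex A → free enzyme + target (k = 44.0 s⁻¹, Ea = 53.0 kJ mol⁻¹)
    second substrate + free enzyme ⇌ complex B (K = 250 M⁻¹, k = 59000 M⁻¹ s⁻¹, Ea = 19.0 kJ mol⁻¹, ΔH = −50.0 kJ mol⁻¹)
    complex B → free enzyme + second product (k = 73.0 s⁻¹, Ea = 61.0 kJ mol⁻¹)
    2 free enzyme → spent catalyst (k = 6500 M⁻¹ s⁻¹, Ea = 27.0 kJ mol⁻¹)
    precatalyst → free enzyme (k = 0.00620 s⁻¹, Ea = 87.0 kJ mol⁻¹)
    (constants at 5 °C)

- Epsilon's 42.0% corresponds to an exponent of 0.545, which is 1.96 times the one from g. A neighbouring flask is epsilon with 0.085 mol% of precatalyst, 2.50 times the catalyst. Multiplying the exponent from g by both factors gives 1.36, hence 74.3% target. The neighbouring flask holds 59.9% at 6.00 min, with 80.7% of its catalyst as spent catalyst, against 72.1% in epsilon.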